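**Retrosynthetic overview**

1. The C7 ketone is cut at the C7–C(=O) bond, back to a C7 aryllithium (from a C7 bromide) and 3-(4-methoxyphenyl)propanal, with oxidation afterwards. The C5 prenyl group comes from directed ortho-metalation between the two MOM ethers. Both phenols are unmasked last.
2. The CMe2OH group on C2 comes from a C2 methyl ester and MeMgBr, and the ester from an N-acyl oxazolidinone.
3. The plan rests on C2 of the dihydrofuran ring (ring B): it bears O1, one H, the C3 methylene and a carboxyl-level carbon, so it is the α-carbon of an aryloxyacetic acid, and C3 is a benzylic carbon on C3a. The C2–C3 bond is made by intramolecular alkylation of the sodium enolate of an N-(aryloxyacetyl)-(R)-4-benzyloxazolidinone with the ortho CH2Br group, which closes ring B and sets C2 as S.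
4. The cyclisation precursor comes from 2,4,6-trihydroxybenzaldehyde: the formyl carbon becomes C3, the chelated OH becomes O1, and a bromine placed ortho to that OH becomes C7–Br. The enolate cannot attack this bromine (an ester at C7 would invite Claisen-type attack), and it later serves as the handle for the acyl chain.
5. Ring order: ring A (benzene) and the anisyl ring are bought; ring B is the only ring formed (step 7).

Key step: step 7

Remark on the chemistry: the carbinol carbon created in step 10 is not controlled and is destroyed by the oxidation in step 12, so 19 and 22 are carried as mixtures of two epimers at that carbon; C2 is the only stereocentre of the target.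

**Route**

Step 1
Reactants: 1 2,4,6-trihydroxybenzaldehyde
Product: 3 2-hydroxy-4,6-bis(methoxymethoxy)benzaldehyde, via 4-mono-MOM ether 2 (not isolated)
Conditions: MOMCl (2.2 equiv), i-Pr2NEt (2.5 equiv), CH2Cl2, 0 °C → rt
Reagents that add atoms: chloromethyl methyl ether, COCCl
Why: O-alkylation (MOM protection) of the para OH and of one ortho OH; the remaining ortho OH is hydrogen-bonded to the formyl group, is the least reactive, and should stay free to become O1.

Step 2
Reactants: 3 2-hydroxy-4,6-bis(methoxymethoxy)benzaldehyde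
Product: 4 3-bromo-2-hydroxy-4,6-bis(methoxymethoxy)benzaldehyde
Conditions: NBS (1.0 equiv), i-Pr2NH (10 mol %), CH2Cl2, −20 °C → 0 °C
Reagents that add atoms: N-bromosuccinimide, O=C1CCC(=O)N1Br
Why: Electrophilic aromatic bromination under amine-catalysed ortho-selective phenol conditions; chelated phenols are halogenated ortho to the OH, and C5 is shielded between two MOM ethers, so bromine should enter at C3, the carbon that becomes C7.

Step 3
Reactants: 4 3-bromo-2-hydroxy-4,6-bis(methoxymethoxy)benzaldehyde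
Product: 5 2-bromo-6-(hydroxymethyl)-3,5-bis(methoxymethoxy)phenol
Conditions: NaBH4, THF/MeOH, 0 °C; pH 7 buffer work-up
Reagents that add atoms: none
Why: Borohydride reduction of the aldehyde to the benzylic alcohol; the aryl bromide and acetals are inert, and a neutral work-up avoids ortho-quinone methide formation.

Step 4
Reactants: 6 (4R)-4-benzyl-1,3-oxazolidin-2-one; 7 bromoacetyl bromide
Product: 9 (4R)-4-benzyl-3-(bromoacetyl)-1,3-oxazolidin-2-one, via lithiated oxazolidinone 8 (not isolated)
Conditions: n-BuLi (1.0 equiv), THF, −78 °C; then 7, −78 °C → 0 °C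
Reagents that add atoms: none
Why: N-acylation of a lithiated oxazolidinone, the standard way of loading this auxiliary; the acyl bromide reacts far faster than the alkyl bromide.

Step 5
Reactants: 5 2-bromo-6-(hydroxymethyl)-3,5-bis(methoxymethoxy)phenol; 9 (4R)-4-benzyl-3-(bromoacetyl)-1,3-oxazolidin-2-one
Product: 10 (4R)-4-benzyl-3-{[2-bromo-6-(hydroxymethyl)-3,5-bis(methoxymethoxy)phenoxy]acetyl}-1,3-oxazolidin-2-one
Conditions: K2CO3 (1.5 equiv), acetone, 0 °C → rt
Reagents that add atoms: none
Why: Williamson ether synthesis; carbonate deprotonates only the phenol, whose phenoxide displaces the highly reactive α-bromo imide bromide while the benzylic alcohol stays free.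

Step 6
Reactants: 10 (4R)-4-benzyl-3-{[2-bromo-6-(hydroxymethyl)-3,5-bis(methoxymethoxy)phenoxy]acetyl}-1,3-oxazolidin-2-one
Product: 11 (4R)-4-benzyl-3-{[2-bromo-6-(bromomethyl)-3,5-bis(methoxymethoxy)phenoxy]acetyl}-1,3-oxazolidin-2-one
Conditions: CBr4 (1.3 equiv), PPh3 (1.3 equiv), CH2Cl2, −20 °C → 0 °C; short silica plug, used at once
Reagents that add atoms: carbon tetrabromide, BrC(Br)(Br)Br
Why: Appel reaction; neutral conditions convert the primary benzylic alcohol to the bromide without touching the MOM acetals or the imide.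

Step 7
Reactants: 11 (4R)-4-benzyl-3-{[2-bromo-6-(bromomethyl)-3,5-bis(methoxymethoxy)phenoxy]acetyl}-1,3-oxazolidin-2-one
Product: 13 (4R)-4-benzyl-3-{[(2S)-7-bromo-4,6-bis(methoxymethoxy)-2,3-dihydro-1-benzofuran-2-yl]carbonyl}-1,3-oxazolidin-2-one, via sodium Z-enolate 12 (not isolated)
Conditions: NaN(SiMe3)2 (1.05 equiv), THF (0.02 M), −78 °C → −45 °C; AcOH, −78 °C
Reagents that add atoms: none
Why: NaN(SiMe3)2 removes a proton from the O–CH2–C(=O) group to give the sodium-chelated Z-enolate 12, whose α-carbon displaces bromide from the CH2Br group on the neighbouring ring carbon in an intramolecular SN2 reaction. The closest known reaction is the Evans-type alkylation of sodium enolates of N-(alkoxyacetyl) oxazolidinones with benzylic and allylic halides, run here intramolecularly. Ring B closes in a 5-(enolexo)-exo-tet mode, forming the C2–C3 bond. C2 is set by the (R)-4-benzyl group, which shields one face of the chelated Z-enolate so that the CH2Br arm must come from the opposite face; with the substituent order OAr > C(=O)N > CH2 > H this should give 2S. The step needs C-alkylation to outrun enolate breakdown and product epimerisation: the benzylic bromide is activated by ortho and para oxygens and held five atoms from the nucleophilic carbon, the C7 bromine offers the enolate no second electrophile, one equivalent of base at −78 °C with an acetic acid quench protects the acidic C2–H, and dilution suppresses dimerisation.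

Step 8
Reactants: 13 (4R)-4-benzyl-3-{[(2S)-7-bromo-4,6-bis(methoxymethoxy)-2,3-dihydro-1-benzofuran-2-yl]carbonyl}-1,3-oxazolidin-2-one
Product: 14 methyl (2S)-7-bromo-4,6-bis(methoxymethoxy)-2,3-dihydro-1-benzofuran-2-carboxylate
Conditions: MeMgBr (1.5 equiv) added to MeOH, then 13 in CH2Cl2, 0 °C; aq NH4Cl
Reagents that add atoms: bromomagnesium methoxide (made from MeMgBr and MeOH), CO[Mg]Br
Why: Transesterification of the imide at its exocyclic carbonyl by the weakly basic magnesium methoxide, which releases the auxiliary and should not epimerise C2.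

Step 9
Reactants: 14 methyl (2S)-7-bromo-4,6-bis(methoxymethoxy)-2,3-dihydro-1-benzofuran-2-carboxylate
Product: 16 2-[(2S)-7-bromo-4,6-bis(methoxymethoxy)-2,3-dihydro-1-benzofuran-2-yl]propan-2-ol, via methyl ketone 15 (not isolated)
Conditions: MeMgBr (3 equiv), THF, −20 °C → 0 °C; aq NH4Cl
Reagents that add atoms: methylmagnesium bromide, C[Mg]Br
Why: Double Grignard addition to the ester; addition to ketone 15 is faster than its enolisation, so C2 should keep its configuration, and the aryl bromide does not exchange with MeMgBr.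

Step 10
Reactants: 16 2-[(2S)-7-bromo-4,6-bis(methoxymethoxy)-2,3-dihydro-1-benzofuran-2-yl]propan-2-ol; 17 3-(4-methoxyphenyl)propanal
Product: 19 1-[(2S)-2-(2-hydroxypropan-2-yl)-4,6-bis(methoxymethoxy)-2,3-dihydro-1-benzofuran-7-yl]-3-(4-methoxyphenyl)propan-1-ol (both epimers at the carbinol carbon), via dilithio species 18 (not isolated)
Conditions: n-BuLi (2.2 equiv), THF, −78 °C; then 17 (1.3 equiv), −78 °C → −40 °C; H2O
Reagents that add atoms: none
Why: After deprotonation of the tertiary OH, bromine–lithium exchange gives the C7 aryllithium, which undergoes 1,2-addition to the aldehyde; the new carbinol centre forms unselectively and is removed in step 12.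

Step 11
Reactants: 19 1-[(2S)-2-(2-hydroxypropan-2-yl)-4,6-bis(methoxymethoxy)-2,3-dihydro-1-benzofuran-7-yl]-3-(4-methoxyphenyl)propan-1-ol; 20 1-bromo-3-methylbut-2-ene (prenyl bromide)
Product: 22 1-[(2S)-2-(2-hydroxypropan-2-yl)-4,6-bis(methoxymethoxy)-5-(3-methylbut-2-en-1-yl)-2,3-dihydro-1-benzofuran-7-yl]-3-(4-methoxyphenyl)propan-1-ol, via trilithio species 21 (not isolated)
Conditions: n-BuLi (3.3 equiv), THF, 0 °C; CuBr·SMe2 (10 mol %), then 20 (1.3 equiv), −78 °C → 0 °C; H2O
Reagents that add atoms: none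
Why: Directed ortho-metalation; once both OH groups are deprotonated, C5–H (the only hydrogen on ring A, flanked by two MOM ethers) is lithiated, and the aryl–metal species is allylated at the primary carbon of prenyl bromide (SN2).

Step 12
Reactants: 22 1-[(2S)-2-(2-hydroxypropan-2-yl)-4,6-bis(methoxymethoxy)-5-(3-methylbut-2-en-1-yl)-2,3-dihydro-1-benzofuran-7-yl]-3-(4-methoxyphenyl)propan-1-ol
Product: 23 1-[(2S)-2-(2-hydroxypropan-2-yl)-4,6-bis(methoxymethoxy)-5-(3-methylbut-2-en-1-yl)-2,3-dihydro-1-benzofuran-7-yl]-3-(4-methoxyphenyl)propan-1-one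
Conditions: Dess–Martin periodinane (1.3 equiv), pyridine, CH2Cl2, 0 °C → rt
Reagents that add atoms: none
Why: Dess–Martin oxidation of the secondary benzylic alcohol to the aryl ketone; the tertiary alcohol cannot be oxidised, and the prenyl group and acetals are inert.

Step 13
Reactants: 23 1-[(2S)-2-(2-hydroxypropan-2-yl)-4,6-bis(methoxymethoxy)-5-(3-methylbut-2-en-1-yl)-2,3-dihydro-1-benzofuran-7-yl]-3-(4-methoxyphenyl)propan-1-one
Product: 25 1-[(2S)-4,6-dihydroxy-2-(2-hydroxypropan-2-yl)-5-(3-methylbut-2-en-1-yl)-2,3-dihydro-1-benzofuran-7-yl]-3-(4-methoxyphenyl)propan-1-one (CNP0150199.1), via 6-hydroxy 4-MOM ether 24 (not isolated)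
Conditions: HCl (ca. 1 M in MeOH), 0 °C → rt, stopped when 24 is consumed
Reagents that add atoms: none
Why: Acid-catalysed acetal exchange with methanol removes both MOM groups, the one ortho to the ketone first; dilute acid at room temperature should spare the prenyl group, the tertiary alcohol and the C2 stereocentre.

**Compound list**

1 | 2,4,6-trihydroxybenzaldehyde | O=Cc1c(O)cc(O)cc1O | starting material
2 | 2,6-dihydroxy-4-(methoxymethoxy)benzaldehyde | O=Cc1c(O)cc(OCOC)cc1O | intermediate
3 | 2-hydroxy-4,6-bis(methoxymethoxy)benzaldehyde | O=Cc1c(O)cc(OCOC)cc1OCOC | intermediate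
4 | 3-bromo-2-hydroxy-4,6-bis(methoxymethoxy)benzaldehyde | O=Cc1c(O)c(Br)c(OCOC)cc1OCOC | intermediate
5 | 2-bromo-6-(hydroxymethyl)-3,5-bis(methoxymethoxy)phenol | OCc1c(O)c(Br)c(OCOC)cc1OCOC | intermediate
6 | (4R)-4-benzyl-1,3-oxazolidin-2-one | O=C1N[C@H](Cc2ccccc2)CO1 | starting material
7 | bromoacetyl bromide | BrCC(=O)Br | starting material
8 | lithium (4R)-4-benzyl-2-oxo-1,3-oxazolidin-3-ide | O=C1[N-][C@H](Cc2ccccc2)CO1.[Li+] | intermediate
9 | (4R)-4-benzyl-3-(bromoacetyl)-1,3-oxazolidin-2-one | O=C(CBr)N1C(=O)OC[C@H]1Cc1ccccc1 | intermediate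
10 | (4R)-4-benzyl-3-{[2-bromo-6-(hydroxymethyl)-3,5-bis(methoxymethoxy)phenoxy]acetyl}-1,3-oxazolidin-2-one | O=C(COc1c(Br)c(OCOC)cc(OCOC)c1CO)N1C(=O)OC[C@H]1Cc1ccccc1 | intermediate
11 | (4R)-4-benzyl-3-{[2-bromo-6-(bromomethyl)-3,5-bis(methoxymethoxy)phenoxy]acetyl}-1,3-oxazolidin-2-one | O=C(COc1c(Br)c(OCOC)cc(OCOC)c1CBr)N1C(=O)OC[C@H]1Cc1ccccc1 | intermediate
12 | sodium (1Z)-1-[(4R)-4-benzyl-2-oxo-1,3-oxazolidin-3-yl]-2-[2-bromo-6-(bromomethyl)-3,5-bis(methoxymethoxy)phenoxy]ethen-1-olate | [Na+].[O-]/C(=C\Oc1c(Br)c(OCOC)cc(OCOC)c1CBr)N1C(=O)OC[C@H]1Cc1ccccc1 | intermediate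
13 | (4R)-4-benzyl-3-{[(2S)-7-bromo-4,6-bis(methoxymethoxy)-2,3-dihydro-1-benzofuran-2-yl]carbonyl}-1,3-oxazolidin-2-one | Brc1c(OCOC)cc(OCOC)c2c1O[C@H](C(=O)N1C(=O)OC[C@H]1Cc1ccccc1)C2 | intermediate
14 | methyl (2S)-7-bromo-4,6-bis(methoxymethoxy)-2,3-dihydro-1-benzofuran-2-carboxylate | Brc1c(OCOC)cc(OCOC)c2c1O[C@H](C(=O)OC)C2 | intermediate
15 | 1-[(2S)-7-bromo-4,6-bis(methoxymethoxy)-2,3-dihydro-1-benzofuran-2-yl]ethan-1-one | Brc1c(OCOC)cc(OCOC)c2c1O[C@H](C(C)=O)C2 | intermediate
16 | 2-[(2S)-7-bromo-4,6-bis(methoxymethoxy)-2,3-dihydro-1-benzofuran-2-yl]propan-2-ol | Brc1c(OCOC)cc(OCOC)c2c1O[C@H](C(C)(C)O)C2 | intermediate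
17 | 3-(4-methoxyphenyl)propanal | COc1ccc(CCC=O)cc1 | starting material
18 | lithium 2-[(2S)-7-lithio-4,6-bis(methoxymethoxy)-2,3-dihydro-1-benzofuran-2-yl]propan-2-olate | [Li]c1c(OCOC)cc(OCOC)c2c1O[C@H](C(C)(C)O[Li])C2 | intermediate
19 | 1-[(2S)-2-(2-hydroxypropan-2-yl)-4,6-bis(methoxymethoxy)-2,3-dihydro-1-benzofuran-7-yl]-3-(4-methoxyphenyl)propan-1-ol (both epimers at the carbinol carbon) | COc1ccc(CCC(O)c2c(OCOC)cc(OCOC)c3c2O[C@H](C(C)(C)O)C3)cc1 | intermediate
20 | 1-bromo-3-methylbut-2-ene (prenyl bromide) | CC(C)=CCBr | starting material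
21 | C5-lithio dilithium dialkoxide of 19 | COc1ccc(CCC(O[Li])c2c(OCOC)c([Li])c(OCOC)c3c2O[C@H](C(C)(C)O[Li])C3)cc1 | intermediate
22 | 1-[(2S)-2-(2-hydroxypropan-2-yl)-4,6-bis(methoxymethoxy)-5-(3-methylbut-2-en-1-yl)-2,3-dihydro-1-benzofuran-7-yl]-3-(4-methoxyphenyl)propan-1-ol (both epimers at the carbinol carbon) | COc1ccc(CCC(O)c2c(OCOC)c(CC=C(C)C)c(OCOC)c3c2O[C@H](C(C)(C)O)C3)cc1 | intermediate
23 | 1-[(2S)-2-(2-hydroxypropan-2-yl)-4,6-bis(methoxymethoxy)-5-(3-methylbut-2-en-1-yl)-2,3-dihydro-1-benzofuran-7-yl]-3-(4-methoxyphenyl)propan-1-one | COc1ccc(CCC(=O)c2c(OCOC)c(CC=C(C)C)c(OCOC)c3c2O[C@H](C(C)(C)O)C3)cc1 | intermediate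
24 | 1-[(2S)-6-hydroxy-2-(2-hydroxypropan-2-yl)-4-(methoxymethoxy)-5-(3-methylbut-2-en-1-yl)-2,3-dihydro-1-benzofuran-7-yl]-3-(4-methoxyphenyl)propan-1-one | COc1ccc(CCC(=O)c2c(O)c(CC=C(C)C)c(OCOC)c3c2O[C@H](C(C)(C)O)C3)cc1 | intermediate
25 | 1-[(2S)-4,6-dihydroxy-2-(2-hydroxypropan-2-yl)-5-(3-methylbut-2-en-1-yl)-2,3-dihydro-1-benzofuran-7-yl]-3-(4-methoxyphenyl)propan-1-one (CNP0150199.1) | COc1ccc(CCC(=O)c2c(O)c(CC=C(C)C)c(O)c3c2O[C@H](C(C)(C)O)C3)cc1 | target

**Step count and risks**

Total step count: 13. Longest linear sequence: 12 steps (steps 1–3 and 5–13, from 1 to 25); step 4 prepares the acylated auxiliary.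

Steps most likely to fail:

Step 7 (key step). What may go wrong: low facial selectivity in the ring closure, breakdown of the imide enolate (loss of the oxazolidinone by way of a ketene) or of the labile benzylic bromide before the C–C bond forms, and epimerisation of the product at C2 by excess base. Fallback, from 5 back to 13: the auxiliary is kept out of the ring closure and used afterwards as a resolving group. Phenol 5 is alkylated with methyl bromoacetate (K2CO3, acetone) to methyl [2-bromo-6-(hydroxymethyl)-3,5-bis(methoxymethoxy)phenoxy]acetate F1. The Appel reaction converts this to methyl [2-bromo-6-(bromomethyl)-3,5-bis(methoxymethoxy)phenoxy]acetate F2. The simple ester enolate (NaN(SiMe3)2, THF, −78 °C) closes the same C2–C3 bond to give racemic methyl 7-bromo-4,6-bis(methoxymethoxy)-2,3-dihydro-1-benzofuran-2-carboxylate F3, and LiOH in THF/H2O gives racemic 7-bromo-4,6-bis(methoxymethoxy)-2,3-dihydro-1-benzofuran-2-carboxylic acid F4. Its mixed pivalic anhydride (pivaloyl chloride, Et3N, THF) acylates lithiated oxazolidinone 8 to give 13 together with the (2R,4R) diastereomeric imide F5; the two imides are separated by chromatography and 13 continues with step 8.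

Step 11. What may go wrong: incomplete lithiation at C5 because the dilithium dialkoxide aggregates, O-prenylation of the alkoxides, or SN2′ attack that delivers the 1,1-dimethylallyl isomer. Fallback, from 19 back to 22: ring A is brominated at its only free carbon with NBS (CH2Cl2, 0 °C) to give 1-[(2S)-5-bromo-2-(2-hydroxypropan-2-yl)-4,6-bis(methoxymethoxy)-2,3-dihydro-1-benzofuran-7-yl]-3-(4-methoxyphenyl)propan-1-ol F6. The prenyl group is then attached by Stille coupling with tributyl(3-methylbut-2-en-1-yl)stannane (Pd2(dba)3, P(t-Bu)3, CsF, dioxane, 90 °C), which needs no strong base and tolerates the free hydroxyl groups, to give 22.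

Step 13. What may go wrong: acid-promoted addition of the C4 or C6 phenol to the prenyl double bond (chroman formation) or ionisation of the tertiary alcohol before both acetals are cleaved. Fallback, from 19 back to 25: the prenyl group is introduced after the acid step. Diol 19 is oxidised with Dess–Martin periodinane to 1-[(2S)-2-(2-hydroxypropan-2-yl)-4,6-bis(methoxymethoxy)-2,3-dihydro-1-benzofuran-7-yl]-3-(4-methoxyphenyl)propan-1-one F7. HCl in MeOH, which can now be used warm, removes both MOM groups to give 1-[(2S)-4,6-dihydroxy-2-(2-hydroxypropan-2-yl)-2,3-dihydro-1-benzofuran-7-yl]-3-(4-methoxyphenyl)propan-1-one F8. C-prenylation of the phenoxide at C5, the only free ring carbon, with prenyl bromide 20 in aqueous KOH at 0 °C then gives 25; O-prenyl ethers are the expected by-products and would be separated.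

Further compounds
F1 | step 7 | methyl [2-bromo-6-(hydroxymethyl)-3,5-bis(methoxymethoxy)phenoxy]acetate | COC(=O)COc1c(Br)c(OCOC)cc(OCOC)c1CO
F2 | step 7 | methyl [2-bromo-6-(bromomethyl)-3,5-bis(methoxymethoxy)phenoxy]acetate | COC(=O)COc1c(Br)c(OCOC)cc(OCOC)c1CBr
F3 | step 7 | methyl 7-bromo-4,6-bis(methoxymethoxy)-2,3-dihydro-1-benzofuran-2-carboxylate (racemate) | COC(=O)C1Cc2c(OCOC)cc(OCOC)c(Br)c2O1
F4 | step 7 | 7-bromo-4,6-bis(methoxymethoxy)-2,3-dihydro-1-benzofuran-2-carboxylic acid (racemate) | OC(=O)C1Cc2c(OCOC)cc(OCOC)c(Br)c2O1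
F5 | step 7 | (4R)-4-benzyl-3-{[(2R)-7-bromo-4,6-bis(methoxymethoxy)-2,3-dihydro-1-benzofuran-2-yl]carbonyl}-1,3-oxazolidin-2-one | Brc1c(OCOC)cc(OCOC)c2c1O[C@@H](C(=O)N1C(=O)OC[C@H]1Cc1ccccc1)C2
F6 | step 11 | 1-[(2S)-5-bromo-2-(2-hydroxypropan-2-yl)-4,6-bis(methoxymethoxy)-2,3-dihydro-1-benzofuran-7-yl]-3-(4-methoxyphenyl)propan-1-ol | COc1ccc(CCC(O)c2c(OCOC)c(Br)c(OCOC)c3c2O[C@H](C(C)(C)O)C3)cc1
F7 | step 13 | 1-[(2S)-2-(2-hydroxypropan-2-yl)-4,6-bis(methoxymethoxy)-2,3-dihydro-1-benzofuran-7-yl]-3-(4-methoxyphenyl)propan-1-one | COc1ccc(CCC(=O)c2c(OCOC)cc(OCOC)c3c2O[C@H](C(C)(C)O)C3)cc1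
F8 | step 13 | 1-[(2S)-4,6-dihydroxy-2-(2-hydroxypropan-2-yl)-2,3-dihydro-1-benzofuran-7-yl]-3-(4-methoxyphenyl)propan-1-one | COc1ccc(CCC(=O)c2c(O)cc(O)c3c2O[C@H](C(C)(C)O)C3)cc1
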